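## Retrosynthetic overview

1. Atom labels for the target: ring C1 (stereocentre, carries C15(=C16H2)–CH2CH2CH=CMe2), C2, C3=C4(CO2Me), C5, C6, C7=C8(Me), C9, C10, C11=C12(Me), C13, C14.
2. The only ring (14-membered) is closed last at C3=C4 by an intramolecular Still–Gennari olefination, which sets the (Z)-enoate.
3. C8–C9 comes from an sp3–sp2 Negishi coupling with an (E)-vinyl iodide that already carries C4–C8 and the phosphonate.
4. C14–C1, the C1 stereocentre and the exocyclic methylene are made together by a copper-catalysed enantioselective SN2′ allylic alkylation.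
5. C9–C14 with the (Z)-C11=C12 alkene is 4-methylanisole, unzipped by Birch reduction and enol-ether ozonolysis; the ring fixes the alkene geometry and the two chain ends come out differentiated.

Assumption: the sense of induction of the chiral copper catalyst in step 7 is assigned by analogy (the mirror-image ligand is used if the opposite sense is found), and compounds 7, 10, 19 and 23 are taken as purchasable.

## Route

Step 1
Reactants: 1 4-methylanisole
Product: 2 1-methoxy-4-methylcyclohexa-1,4-diene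
Conditions: Li, NH3 (l), THF, t-BuOH, −33 °C
Reagents that add atoms: none
Why: Birch reduction leaves both donor substituents on sp2 carbons, giving the 1,4-diene whose ring will lock the C11=C12 geometry as Z.

Step 2
Reactants: 2 1-methoxy-4-methylcyclohexa-1,4-diene
Product: 5 methyl (3Z)-6-hydroxy-4-methylhex-3-enoate, via methoxy hydroperoxide 3 (not isolated), via aldehyde ester 4 (not isolated)
Conditions: O3 (1.0 equiv), CH2Cl2–MeOH, NaHCO3, −78 °C; then NaBH4, −78 → 0 °C
Reagents that add atoms: ozone, O=[O+][O-]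
Why: Chemoselective ozonolysis (Criegee cleavage) of the more electron-rich enol-ether double bond followed by hydride reduction opens the ring to a chain with an ester at C9 and an alcohol at C14, the trisubstituted alkene keeping its ring-derived Z geometry.

Step 3
Reactants: 5 methyl (3Z)-6-hydroxy-4-methylhex-3-enoate
Product: 6 methyl (3Z)-6-iodo-4-methylhex-3-enoate
Conditions: I2, PPh3, imidazole, CH2Cl2, 0 °C
Reagents that add atoms: iodine, II
Why: Appel-type iodination displaces the oxyphosphonium by SN2 at the primary carbon without isomerising the β,γ-unsaturated ester.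

Step 4
Reactants: 7 4,4-diethoxybut-1-yne
Product: 9 5,5-diethoxypent-2-yn-1-ol, via lithium acetylide 8 (not isolated)
Conditions: n-BuLi, THF, −78 °C; (CH2O)n, −78 → 25 °C; H2O
Reagents that add atoms: formaldehyde (as paraformaldehyde), C=O
Why: Deprotonation of the terminal alkyne and 1,2-addition of the acetylide to formaldehyde gives the propargylic alcohol that directs the next step.

Step 5
Reactants: 9 5,5-diethoxypent-2-yn-1-ol; 10 5-bromo-2-methylpent-2-ene
Product: 13 (2E)-5,5-diethoxy-2-(4-methylpent-3-en-1-yl)pent-2-en-1-ol, via Grignard reagent 11 (not isolated), via alkenylmagnesium alkoxide 12 (not isolated)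
Conditions: 10 (3 equiv), Mg, THF, 40 °C; then 9, CuI (10 mol %), THF–Et2O, −10 → 25 °C; H2O
Reagents that add atoms: none
Why: Copper-catalysed anti-carbomagnesiation of the propargylic alkoxide (Duboudin type) puts the homoprenyl group on the carbon next to the carbinol and magnesium on the distal carbon in a five-membered chelate, so protonation gives a single (E)-trisubstituted allylic alcohol.

Step 6
Reactants: 13 (2E)-5,5-diethoxy-2-(4-methylpent-3-en-1-yl)pent-2-en-1-ol
Product: 14 diethyl (2E)-5,5-diethoxy-2-(4-methylpent-3-en-1-yl)pent-2-en-1-yl phosphate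
Conditions: ClP(O)(OEt)2, Et3N, DMAP (cat.), CH2Cl2, 0 °C
Reagents that add atoms: diethyl chlorophosphate, CCOP(=O)(Cl)OCC
Why: O-Phosphorylation of the primary allylic alcohol installs the leaving group for the SN2′ step without touching the acetal.

Step 7
Reactants: 6 methyl (3Z)-6-iodo-4-methylhex-3-enoate; 14 diethyl (2E)-5,5-diethoxy-2-(4-methylpent-3-en-1-yl)pent-2-en-1-yl phosphate
Product: 16 methyl (3Z,7R)-7-(2,2-diethoxyethyl)-4,12-dimethyl-8-methylidenetrideca-3,11-dienoate, via dialkylzinc 15 (not isolated)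
Conditions: 6 (3 equiv), Et2Zn (neat), CuI (0.3 mol %), 50 °C, then vacuum; then 14, Cu(OTf)2 (5 mol %), chiral sulfonate-bearing imidazolinium salt (NHC precursor, 5.5 mol %), THF, −15 °C; H2O
Reagents that add atoms: none
Why: Iodine–zinc exchange gives an ester-tolerant dialkylzinc, and copper-catalysed enantioselective SN2′ allylic alkylation delivers the alkyl group to C1 anti to the phosphate under control of the chiral NHC–copper complex, creating the (R) stereocentre and the 1,1-disubstituted alkene in one operation.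

Step 8
Reactants: 16 methyl (3Z,7R)-7-(2,2-diethoxyethyl)-4,12-dimethyl-8-methylidenetrideca-3,11-dienoate
Product: 17 (3Z,7R)-7-(2,2-diethoxyethyl)-4,12-dimethyl-8-methylidenetrideca-3,11-dien-1-ol
Conditions: i-Bu2AlH (2.5 equiv), CH2Cl2, −78 → 0 °C; aq. KNaC4H4O6
Reagents that add atoms: none
Why: Hydride reduction of the ester to the primary alcohol at low temperature leaves the acetal, the alkenes and the C1 stereocentre untouched.

Step 9
Reactants: 17 (3Z,7R)-7-(2,2-diethoxyethyl)-4,12-dimethyl-8-methylidenetrideca-3,11-dien-1-ol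
Product: 18 (3Z,7R)-7-(2,2-diethoxyethyl)-1-iodo-4,12-dimethyl-8-methylidenetrideca-3,11-diene
Conditions: I2, PPh3, imidazole, CH2Cl2, 0 °C
Reagents that add atoms: iodine, II
Why: Appel-type iodination (SN2 at the primary carbinol) under imidazole buffering keeps the acetal intact.

Step 10
Reactants: 19 pent-3-yn-1-ol
Product: 20 pent-3-yn-1-yl 4-methylbenzenesulfonate
Conditions: TsCl, Et3N, DMAP (cat.), CH2Cl2, 0 → 25 °C
Reagents that add atoms: 4-methylbenzenesulfonyl chloride, Cc1ccc(cc1)S(Cl)(=O)=O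
Why: Sulfonylation of the primary alcohol gives a leaving group that is inert to the hydrozirconation that follows.

Step 11
Reactants: 20 pent-3-yn-1-yl 4-methylbenzenesulfonate
Product: 22 (3E)-4-iodopent-3-en-1-yl 4-methylbenzenesulfonate, via alkenylzirconocene chloride 21 (not isolated)
Conditions: Cp2Zr(H)Cl (1.5 equiv), THF, 45 °C; then I2, 0 °C
Reagents that add atoms: iodine, II
Why: Hydrozirconation adds H and Zr syn with Zr on the less hindered methyl-bearing carbon (about 9:1 after equilibration, minor regioisomer removed by chromatography), and iodinolysis with retention gives the (E)-2-iodoalkene that becomes the (E)-C7=C8 bond.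

Step 12
Reactants: 22 (3E)-4-iodopent-3-en-1-yl 4-methylbenzenesulfonate; 23 methyl 2-[bis(2,2,2-trifluoroethoxy)phosphoryl]acetate
Product: 25 methyl (5E)-2-[bis(2,2,2-trifluoroethoxy)phosphoryl]-6-iodohept-5-enoate, via sodium phosphonoacetate 24 (not isolated)
Conditions: 23 (2 equiv), NaH, DMF, 0 °C; then 22, NaI (10 mol %), 60 °C
Reagents that add atoms: none
Why: C-Alkylation (SN2) of the stabilised phosphonoacetate anion by the primary tosylate, helped by in situ Finkelstein exchange, leaves the vinyl iodide untouched.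

Step 13
Reactants: 18 (3Z,7R)-7-(2,2-diethoxyethyl)-1-iodo-4,12-dimethyl-8-methylidenetrideca-3,11-diene; 25 methyl (5E)-2-[bis(2,2,2-trifluoroethoxy)phosphoryl]-6-iodohept-5-enoate
Product: 27 methyl (2RS,5E,9Z,13R)-2-[bis(2,2,2-trifluoroethoxy)phosphoryl]-13-(2,2-diethoxyethyl)-6,10,18-trimethyl-14-methylidenenonadeca-5,9,17-trienoate, via alkylzinc iodide 26 (not isolated)
Conditions: 18, Zn dust, LiCl, THF, 40 °C; then 25, Pd(OAc)2 (2 mol %), SPhos (4 mol %), THF, 25 °C
Reagents that add atoms: none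
Why: Zinc insertion into the primary iodide and Negishi sp3–sp2 cross-coupling form C8–C9 with retention of the (E)-alkene geometry, the weakly basic alkylzinc tolerating the acetal and the acidic phosphonoacetate C–H.

Step 14
Reactants: 27 methyl (2RS,5E,9Z,13R)-2-[bis(2,2,2-trifluoroethoxy)phosphoryl]-13-(2,2-diethoxyethyl)-6,10,18-trimethyl-14-methylidenenonadeca-5,9,17-trienoate
Product: 28 methyl (2RS,5E,9Z,13R)-2-[bis(2,2,2-trifluoroethoxy)phosphoryl]-6,10,18-trimethyl-14-methylidene-13-(2-oxoethyl)nonadeca-5,9,17-trienoate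
Conditions: PPTS (20 mol %), acetone–H2O (10:1), 50 °C
Reagents that add atoms: water, O
Why: Mild acid-catalysed acetal hydrolysis frees the C3 aldehyde, and C1 is β to the carbonyl so it cannot epimerise.

Step 15
Reactants: 28 methyl (2RS,5E,9Z,13R)-2-[bis(2,2,2-trifluoroethoxy)phosphoryl]-6,10,18-trimethyl-14-methylidene-13-(2-oxoethyl)nonadeca-5,9,17-trienoate
Product: 30 methyl (1Z,4R,7Z,11E)-7,11-dimethyl-4-(6-methylhepta-1,5-dien-2-yl)cyclotetradeca-1,7,11-triene-1-carboxylate, via potassium phosphonate carbanion 29 (not isolated)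
Conditions: K2CO3, 18-crown-6, toluene, 0.5 mM, syringe-pump addition, 25 °C
Reagents that add atoms: none
Why: Intramolecular Still–Gennari (Horner–Wadsworth–Emmons) olefination under high dilution closes the 14-membered ring, the electron-poor bis(trifluoroethyl) phosphonate eliminating kinetically to the (Z)-enoate (C2 cis to CO2Me).

## Compound list

1 | 4-methylanisole | COc1ccc(C)cc1 | starting material
2 | 1-methoxy-4-methylcyclohexa-1,4-diene | COC1=CCC(C)=CC1 | intermediate
3 | methyl (3Z)-6-hydroperoxy-6-methoxy-4-methylhex-3-enoate | COC(=O)C/C=C(/C)CC(OC)OO | intermediate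
4 | methyl (3Z)-4-methyl-6-oxohex-3-enoate | COC(=O)C/C=C(/C)CC=O | intermediate
5 | methyl (3Z)-6-hydroxy-4-methylhex-3-enoate | COC(=O)C/C=C(/C)CCO | intermediate
6 | methyl (3Z)-6-iodo-4-methylhex-3-enoate | COC(=O)C/C=C(/C)CCI | intermediate
7 | 4,4-diethoxybut-1-yne | CCOC(CC#C)OCC | starting material
8 | (4,4-diethoxybut-1-yn-1-yl)lithium | CCOC(CC#C[Li])OCC | intermediate
9 | 5,5-diethoxypent-2-yn-1-ol | CCOC(CC#CCO)OCC | intermediate
10 | 5-bromo-2-methylpent-2-ene | CC(C)=CCCBr | starting material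
11 | (4-methylpent-3-en-1-yl)magnesium bromide | CC(C)=CCC[Mg]Br | intermediate
12 | bromomagnesium (2Z)-3-(bromomagnesio)-5,5-diethoxy-2-(4-methylpent-3-en-1-yl)pent-2-en-1-olate | CCOC(C/C([Mg]Br)=C(\CCC=C(C)C)CO[Mg]Br)OCC | intermediate
13 | (2E)-5,5-diethoxy-2-(4-methylpent-3-en-1-yl)pent-2-en-1-ol | CCOC(C/C=C(\CCC=C(C)C)CO)OCC | intermediate
14 | diethyl (2E)-5,5-diethoxy-2-(4-methylpent-3-en-1-yl)pent-2-en-1-yl phosphate | CCOC(C/C=C(\CCC=C(C)C)COP(=O)(OCC)OCC)OCC | intermediate
15 | bis[(3Z)-6-methoxy-3-methyl-6-oxohex-3-en-1-yl]zinc | COC(=O)C/C=C(/C)CC[Zn]CC/C(C)=C\CC(=O)OC | intermediate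
16 | methyl (3Z,7R)-7-(2,2-diethoxyethyl)-4,12-dimethyl-8-methylidenetrideca-3,11-dienoate | COC(=O)C/C=C(/C)CC[C@H](CC(OCC)OCC)C(=C)CCC=C(C)C | intermediate
17 | (3Z,7R)-7-(2,2-diethoxyethyl)-4,12-dimethyl-8-methylidenetrideca-3,11-dien-1-ol | OCC/C=C(/C)CC[C@H](CC(OCC)OCC)C(=C)CCC=C(C)C | intermediate
18 | (3Z,7R)-7-(2,2-diethoxyethyl)-1-iodo-4,12-dimethyl-8-methylidenetrideca-3,11-diene | ICC/C=C(/C)CC[C@H](CC(OCC)OCC)C(=C)CCC=C(C)C | intermediate
19 | pent-3-yn-1-ol | CC#CCCO | starting material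
20 | pent-3-yn-1-yl 4-methylbenzenesulfonate | CC#CCCOS(=O)(=O)c1ccc(C)cc1 | intermediate
21 | chlorobis(cyclopentadienyl)[(2E)-5-(4-methylbenzenesulfonyloxy)pent-2-en-2-yl]zirconium | C/C(=C\CCOS(=O)(=O)c1ccc(C)cc1)[Zr](Cl)(C1C=CC=C1)C1C=CC=C1 | intermediate
22 | (3E)-4-iodopent-3-en-1-yl 4-methylbenzenesulfonate | C/C(I)=C\CCOS(=O)(=O)c1ccc(C)cc1 | intermediate
23 | methyl 2-[bis(2,2,2-trifluoroethoxy)phosphoryl]acetate | COC(=O)CP(=O)(OCC(F)(F)F)OCC(F)(F)F | starting material
24 | sodium salt of the carbanion of 23 | [Na+].COC(=O)[CH-]P(=O)(OCC(F)(F)F)OCC(F)(F)F | intermediate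
25 | methyl (5E)-2-[bis(2,2,2-trifluoroethoxy)phosphoryl]-6-iodohept-5-enoate (racemic at C2) | COC(=O)C(CC/C=C(\C)I)P(=O)(OCC(F)(F)F)OCC(F)(F)F | intermediate
26 | [(3Z,7R)-7-(2,2-diethoxyethyl)-4,12-dimethyl-8-methylidenetrideca-3,11-dien-1-yl](iodo)zinc | I[Zn]CC/C=C(/C)CC[C@H](CC(OCC)OCC)C(=C)CCC=C(C)C | intermediate
27 | methyl (2RS,5E,9Z,13R)-2-[bis(2,2,2-trifluoroethoxy)phosphoryl]-13-(2,2-diethoxyethyl)-6,10,18-trimethyl-14-methylidenenonadeca-5,9,17-trienoate | COC(=O)C(CC/C=C(\C)CC/C=C(/C)CC[C@H](CC(OCC)OCC)C(=C)CCC=C(C)C)P(=O)(OCC(F)(F)F)OCC(F)(F)F | intermediate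
28 | methyl (2RS,5E,9Z,13R)-2-[bis(2,2,2-trifluoroethoxy)phosphoryl]-6,10,18-trimethyl-14-methylidene-13-(2-oxoethyl)nonadeca-5,9,17-trienoate | COC(=O)C(CC/C=C(\C)CC/C=C(/C)CC[C@H](CC=O)C(=C)CCC=C(C)C)P(=O)(OCC(F)(F)F)OCC(F)(F)F | intermediate
29 | potassium salt of the C2 carbanion of 28 | [K+].COC(=O)[C-](CC/C=C(\C)CC/C=C(/C)CC[C@H](CC=O)C(=C)CCC=C(C)C)P(=O)(OCC(F)(F)F)OCC(F)(F)F | intermediate
30 | methyl (1Z,4R,7Z,11E)-7,11-dimethyl-4-(6-methylhepta-1,5-dien-2-yl)cyclotetradeca-1,7,11-triene-1-carboxylate | C=C(CCC=C(C)C)[C@H]1C/C=C(\C(=O)OC)CC/C=C(\C)CC/C=C(/C)CC1 | target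

## Step count and risks

Total: 15 steps. Longest linear sequence: 9 steps (1, 2, 3, 7, 8, 9, 13, 14, 15).

**Step 7 (most uncertain).** The copper-catalysed SN2′ alkylation uses a functionalised dialkylzinc on an aliphatic 2,3-disubstituted allylic phosphate; enantioselectivity and SN2′/SN2 ratio are extrapolated from simpler substrates, and one alkyl group of 15 is wasted. The fallback sets out from 6 and returns at 16, replacing catalytic induction by reagent-controlled boronate homologation. Iodide 6 is borylated (B2pin2, CuI, PPh3, LiOMe, DMF) to methyl (3Z)-4-methyl-6-(4,4,5,5-tetramethyl-1,3,2-dioxaborolan-2-yl)hex-3-enoate F1. Commercial 3,3-diethoxypropan-1-ol is acylated (i-Pr2NCOCl) to 3,3-diethoxypropyl N,N-di(propan-2-yl)carbamate F2, which s-BuLi/(+)-sparteine deprotonates to (1R)-3,3-diethoxy-1-lithiopropyl N,N-di(propan-2-yl)carbamate F3. Trapping F3 with F1 and 1,2-metallate rearrangement give methyl (3Z,7R)-9,9-diethoxy-4-methyl-7-(4,4,5,5-tetramethyl-1,3,2-dioxaborolan-2-yl)non-3-enoate F4. 6-Methylhept-5-en-2-one is converted to N′-(6-methylhept-5-en-2-ylidene)-2,4,6-tri(propan-2-yl)benzenesulfonohydrazide F5, and a Shapiro reaction (n-BuLi) gives (6-methylhepta-1,5-dien-2-yl)lithium F6. Zweifel olefination of F4 with F6 (then I2, NaOMe) transfers C1 to the alkenyl carbon with retention and gives 16; the methyl ester is the weak point of this sequence.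

**Step 15.** The macrocyclic Still–Gennari reaction can oligomerise or lose Z-selectivity in the ring-forming transition state. The fallback sets out from 18 and returns at 30, moving the ring closure to C8–C9. Hydrolysis of 18 (PPTS, acetone–H2O) gives (3R,6Z)-9-iodo-6-methyl-3-(6-methylhepta-1,5-dien-2-yl)non-6-enal F7. Intermolecular Still–Gennari olefination of F7 with 25 (KN(SiMe3)2, 18-crown-6, THF, −78 °C) gives methyl (2Z,5R,8Z)-11-iodo-2-[(3E)-4-iodopent-3-en-1-yl]-8-methyl-5-(6-methylhepta-1,5-dien-2-yl)undeca-2,8-dienoate F8. Zinc (Zn, LiCl) inserts selectively into the alkyl iodide to give the alkylzinc iodide of F8 (iodozinc at C11) F9, and intramolecular Negishi coupling (Pd(OAc)2, SPhos, high dilution) gives 30.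

**Step 5.** Copper-catalysed carbomagnesiation of an internal alkynol with a primary alkyl Grignard reagent can be sluggish and low-yielding. The fallback sets out from 9 and returns at 13, replacing carbometalation by hydrometalation and cross-coupling. trans-Hydroalumination of 9 with LiAlH4/AlCl3 (60:1) and iodinolysis puts iodine on the carbinol-proximal carbon and gives (2Z)-5,5-diethoxy-2-iodopent-2-en-1-ol F10. Grignard reagent 11 is transmetalated with ZnBr2 to bromo(4-methylpent-3-en-1-yl)zinc F11, and Negishi coupling of F10 with F11 (PdCl2(dppf), THF) proceeds with retention to give 13.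

## Further compounds

F1 | step 7 | methyl (3Z)-4-methyl-6-(4,4,5,5-tetramethyl-1,3,2-dioxaborolan-2-yl)hex-3-enoate | COC(=O)C/C=C(/C)CCB1OC(C)(C)C(C)(C)O1
F2 | step 7 | 3,3-diethoxypropyl N,N-di(propan-2-yl)carbamate | CCOC(CCOC(=O)N(C(C)C)C(C)C)OCC
F3 | step 7 | (1R)-3,3-diethoxy-1-lithiopropyl N,N-di(propan-2-yl)carbamate | CCOC(C[C@@H]([Li])OC(=O)N(C(C)C)C(C)C)OCC
F4 | step 7 | methyl (3Z,7R)-9,9-diethoxy-4-methyl-7-(4,4,5,5-tetramethyl-1,3,2-dioxaborolan-2-yl)non-3-enoate | COC(=O)C/C=C(/C)CC[C@H](CC(OCC)OCC)B1OC(C)(C)C(C)(C)O1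
F5 | step 7 | N′-(6-methylhept-5-en-2-ylidene)-2,4,6-tri(propan-2-yl)benzenesulfonohydrazide | CC(CCC=C(C)C)=NNS(=O)(=O)c1c(C(C)C)cc(C(C)C)cc1C(C)C
F6 | step 7 | (6-methylhepta-1,5-dien-2-yl)lithium | [Li]C(=C)CCC=C(C)C
F7 | step 15 | (3R,6Z)-9-iodo-6-methyl-3-(6-methylhepta-1,5-dien-2-yl)non-6-enal | ICC/C=C(/C)CC[C@H](CC=O)C(=C)CCC=C(C)C
F8 | step 15 | methyl (2Z,5R,8Z)-11-iodo-2-[(3E)-4-iodopent-3-en-1-yl]-8-methyl-5-(6-methylhepta-1,5-dien-2-yl)undeca-2,8-dienoate | COC(=O)/C(CC/C=C(\C)I)=C\C[C@@H](CC/C(C)=C\CCI)C(=C)CCC=C(C)C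
F9 | step 15 | alkylzinc iodide of F8 (iodozinc at C11) | COC(=O)/C(CC/C=C(\C)I)=C\C[C@@H](CC/C(C)=C\CC[Zn]I)C(=C)CCC=C(C)C
F10 | step 5 | (2Z)-5,5-diethoxy-2-iodopent-2-en-1-ol | CCOC(C/C=C(\I)CO)OCC
F11 | step 5 | bromo(4-methylpent-3-en-1-yl)zinc | CC(C)=CCC[Zn]Br
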